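**Plan**

1. Retrosynthesis first cuts the eight O–CH3 bonds, then the C8–C9 bond of each nonanone chain (C9 is the ring-bound carbon), each as a C=C. This leads back to one biaryl dialdehyde and one keto ylide that is used twice.
2. Next the biaryl bond C5–C1' is cut. Ring A carries the chain at C1, oxygens at C3 and C4, and the biaryl carbon C5. Ring B has the biaryl carbon C1', oxygens at C3' and C4', and the chain at C6'.
3. The enabling feature: the C4 oxygen of ring A is ortho to C5, and the chain carbon on C6' of ring B is ortho to C1'. These two neighbours can be tied as an aryl ester O–C(=O), with the ring B chain carbon held at the acid oxidation level.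
4. The ester is cut to methyl vanillate and 2-bromo-4,5-dimethoxybenzoic acid. The chain unit is cut at aryl–C(=O) to 2-lithio-1,3-dimethoxybenzene and the Weinreb amide of 8-bromooctanoic acid.
5. Forward: esterification; Pd-catalysed C–H arylation closes the only ring made (a temporary six-membered lactone); LiAlH4 opens it; the phenol is capped; both benzylic alcohols are oxidised; both chains are joined in one double Wittig reaction; hydrogenation; global demethylation.
6. Stereochemistry: none to set. The target has no stereocentre, and alkene geometry is erased by hydrogenation.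

Key step: step 2

Remark: the biaryl axis of the target carries only two ortho substituents (the C4 hydroxyl and the ring B chain) and is taken as freely rotating. The alkene isomer mixture from step 9 is carried on unseparated.

**Route**

Step 1
Reactants: 1 methyl vanillate; 2 2-bromo-4,5-dimethoxybenzoic acid
Product: 3 2-methoxy-4-(methoxycarbonyl)phenyl 2-bromo-4,5-dimethoxybenzoate
Conditions: EDC·HCl, DMAP (0.2 equiv), CH2Cl2, 0 °C → rt
Reagents that add atoms: none
Why: Steglich esterification, in which the carbodiimide activates acid 2 and DMAP transfers the acyl group to the phenol of 1, while the aryl bromide, methyl ester and ethers are inert.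

Step 2
Reactants: 3 2-methoxy-4-(methoxycarbonyl)phenyl 2-bromo-4,5-dimethoxybenzoate
Product: 4 methyl 4,8,9-trimethoxy-6-oxo-6H-benzo[c]chromene-2-carboxylate
Conditions: Pd(OAc)2 (5 mol%), PCy3·HBF4 (10 mol%), K2CO3 (2 equiv), t-BuCO2H (30 mol%), DMA, 120 °C, Ar
Reagents that add atoms: none
Why: Zerovalent palladium generated from Pd(OAc)2 and PCy3 inserts into the C–Br bond of ring B, carbonate/pivalate-assisted concerted metalation–deprotonation palladates the ring A C–H ortho to the ester oxygen to give a seven-membered diaryl palladacycle of divalent palladium, and reductive elimination forms the C5–C1' biaryl bond. The closest known reaction type is the palladium-catalysed intramolecular direct arylation of aryl 2-halobenzoates to benzo[c]chromen-6-ones, the first half of the biaryl-lactone tactic. The one ring closed is the six-membered lactone, completed by C–C bond formation between two sp2 carbons that are the termini of the six-atom chain C5–C4–O–C(=O)–C6'–C1', that is by contraction of the palladacycle on reductive elimination. No stereocentre arises and the lactone holds the biaryl planar. The step needs site selectivity on ring A and the tether secures it, since of the two carbons ortho to the ester oxygen one carries the methoxy group and only C5–H is within reach; the para methoxycarbonyl group also makes this C–H more acidic, which favours deprotonative palladation. Chemoselectivity against ester cleavage and hydrodebromination is sought with anhydrous carbonate in DMA and the bulky electron-rich phosphine.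

Step 3
Reactants: 4 methyl 4,8,9-trimethoxy-6-oxo-6H-benzo[c]chromene-2-carboxylate
Product: 5 4-(hydroxymethyl)-2-[2-(hydroxymethyl)-4,5-dimethoxyphenyl]-6-methoxyphenol
Conditions: LiAlH4 (3 equiv), THF, 0 °C → rt; aq. KNaC4H4O6 (potassium sodium tartrate) work-up
Reagents that add atoms: none
Why: Hydride reduction opens the biaryl lactone to phenol plus benzylic alcohol and reduces the methyl ester to the second benzylic alcohol (reductive lactone cleavage), and the neutral tartrate work-up avoids acid-promoted closure of the electron-rich benzylic alcohol onto the phenol.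

Step 4
Reactants: 5 4-(hydroxymethyl)-2-[2-(hydroxymethyl)-4,5-dimethoxyphenyl]-6-methoxyphenol
Product: 6 {2-[5-(hydroxymethyl)-2,3-dimethoxyphenyl]-4,5-dimethoxyphenyl}methanol
Conditions: MeI, K2CO3, acetone, reflux
Reagents that add atoms: iodomethane, CI
Why: Williamson etherification in which K2CO3 deprotonates only the phenol and not the benzylic alcohols, and capping this oxygen prevents lactol formation and re-oxidation to the lactone in the next step.

Step 5
Reactants: 6 {2-[5-(hydroxymethyl)-2,3-dimethoxyphenyl]-4,5-dimethoxyphenyl}methanol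
Product: 7 3-(2-formyl-4,5-dimethoxyphenyl)-4,5-dimethoxybenzaldehyde
Conditions: MnO2 (activated, excess), CH2Cl2, rt
Reagents that add atoms: none
Why: MnO2 oxidation of benzylic alcohols stops at the aldehyde, and both alcohols are primary, benzylic and electron-rich.

Step 6
Reactants: 8 8-bromooctanoic acid
Product: 9 8-bromo-N-methoxy-N-methyloctanamide
Conditions: MeNHOMe·HCl, EDC·HCl, i-Pr2NEt, DMAP (cat.), CH2Cl2, 0 °C → rt
Reagents that add atoms: N,O-dimethylhydroxylamine hydrochloride, CNOC.Cl
Why: Carbodiimide amide coupling to the Weinreb amide is much faster than displacement of the primary bromide by the hydroxylamine or the hindered amine base.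

Step 7
Reactants: 9 8-bromo-N-methoxy-N-methyloctanamide; 10 1,3-dimethoxybenzene
Product: 12 8-bromo-1-(2,6-dimethoxyphenyl)octan-1-one, via 2,6-dimethoxyphenyllithium 11 (not isolated)
Conditions: 10, n-BuLi, THF, 0 °C → rt; then added to 9, THF, −78 → −20 °C; aq. NH4Cl
Reagents that add atoms: none
Why: Directed ortho-lithiation places lithium between the two methoxy groups, and Weinreb ketone synthesis through the chelated tetrahedral adduct gives the ketone without over-addition, acylation at low temperature being faster than substitution at the primary bromide.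

Step 8
Reactants: 12 8-bromo-1-(2,6-dimethoxyphenyl)octan-1-one
Product: 13 [8-(2,6-dimethoxyphenyl)-8-oxooctyl]triphenylphosphonium bromide
Conditions: PPh3, MeCN, reflux
Reagents that add atoms: triphenylphosphine, c1ccc(cc1)P(c1ccccc1)c1ccccc1
Why: SN2 quaternisation of triphenylphosphine by the primary alkyl bromide, to which the hindered ketone is inert.

Step 9
Reactants: 7 3-(2-formyl-4,5-dimethoxyphenyl)-4,5-dimethoxybenzaldehyde; 13 [8-(2,6-dimethoxyphenyl)-8-oxooctyl]triphenylphosphonium bromide (2.5 equiv)
Product: 15 1-(2,6-dimethoxyphenyl)-9-{3-[2-[9-(2,6-dimethoxyphenyl)-9-oxonon-1-en-1-yl]-4,5-dimethoxyphenyl]-4,5-dimethoxyphenyl}non-8-en-1-one (mainly Z at both alkenes), via [8-(2,6-dimethoxyphenyl)-8-oxooctylidene]triphenylphosphorane 14 (not isolated)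
Conditions: 13, KN(SiMe3)2 (2.4 equiv), THF, −78 °C; then 7, −78 °C → rt
Reagents that add atoms: none
Why: Double Wittig olefination, in which the amide base removes the more acidic P–CH2 proton rather than the α-proton of the twisted, doubly ortho-substituted aryl ketone, and the unstabilised ylide attacks the two non-enolisable aldehydes far faster than the shielded ketones; the alkene geometry is irrelevant.

Step 10
Reactants: 15 1-(2,6-dimethoxyphenyl)-9-{3-[2-[9-(2,6-dimethoxyphenyl)-9-oxonon-1-en-1-yl]-4,5-dimethoxyphenyl]-4,5-dimethoxyphenyl}non-8-en-1-one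
Product: 16 1-(2,6-dimethoxyphenyl)-9-{3-[2-[9-(2,6-dimethoxyphenyl)-9-oxononyl]-4,5-dimethoxyphenyl]-4,5-dimethoxyphenyl}nonan-1-one
Conditions: H2 (1 atm), Pd/C (10% palladium on carbon), EtOAc, rt
Reagents that add atoms: none
Why: Heterogeneous catalytic hydrogenation saturates the two styrene-type double bonds, while the hindered diaryl-flanked ketones and the aryl ethers are not reduced at ambient pressure.

Step 11
Reactants: 16 1-(2,6-dimethoxyphenyl)-9-{3-[2-[9-(2,6-dimethoxyphenyl)-9-oxononyl]-4,5-dimethoxyphenyl]-4,5-dimethoxyphenyl}nonan-1-one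
Product: 17 1-(2,6-dihydroxyphenyl)-9-{3-[2-[9-(2,6-dihydroxyphenyl)-9-oxononyl]-4,5-dihydroxyphenyl]-4,5-dihydroxyphenyl}nonan-1-one
Conditions: BBr3 (20 equiv), CH2Cl2, −78 °C → rt; then MeOH, H2O, 0 °C, under Ar
Reagents that add atoms: none
Why: Lewis-acid cleavage of aryl methyl ethers, in which bromide attacks the methyl group of each boron–ether adduct; the four ethers ortho to the ketones are assisted by carbonyl chelation, and hydrolysis releases the eight phenols.

**Compound list**

1 | methyl vanillate (methyl 4-hydroxy-3-methoxybenzoate) | COC(=O)c1ccc(O)c(OC)c1 | starting material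
2 | 2-bromo-4,5-dimethoxybenzoic acid | COc1cc(Br)c(C(=O)O)cc1OC | starting material
3 | 2-methoxy-4-(methoxycarbonyl)phenyl 2-bromo-4,5-dimethoxybenzoate | COC(=O)c1ccc(OC(=O)c2cc(OC)c(OC)cc2Br)c(OC)c1 | intermediate
4 | methyl 4,8,9-trimethoxy-6-oxo-6H-benzo[c]chromene-2-carboxylate | COC(=O)c1cc(OC)c2OC(=O)c3cc(OC)c(OC)cc3-c2c1 | intermediate
5 | 4-(hydroxymethyl)-2-[2-(hydroxymethyl)-4,5-dimethoxyphenyl]-6-methoxyphenol | OCc1cc(OC)c(O)c(-c2cc(OC)c(OC)cc2CO)c1 | intermediate
6 | {2-[5-(hydroxymethyl)-2,3-dimethoxyphenyl]-4,5-dimethoxyphenyl}methanol | OCc1cc(OC)c(OC)c(-c2cc(OC)c(OC)cc2CO)c1 | intermediate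
7 | 3-(2-formyl-4,5-dimethoxyphenyl)-4,5-dimethoxybenzaldehyde | O=Cc1cc(OC)c(OC)c(-c2cc(OC)c(OC)cc2C=O)c1 | intermediate
8 | 8-bromooctanoic acid | OC(=O)CCCCCCCBr | starting material
9 | 8-bromo-N-methoxy-N-methyloctanamide | CON(C)C(=O)CCCCCCCBr | intermediate
10 | 1,3-dimethoxybenzene | COc1cccc(OC)c1 | starting material
11 | 2,6-dimethoxyphenyllithium | [Li]c1c(OC)cccc1OC | intermediate (not isolated)
12 | 8-bromo-1-(2,6-dimethoxyphenyl)octan-1-one | COc1cccc(OC)c1C(=O)CCCCCCCBr | intermediate
13 | [8-(2,6-dimethoxyphenyl)-8-oxooctyl]triphenylphosphonium bromide | COc1cccc(OC)c1C(=O)CCCCCCC[P+](c1ccccc1)(c1ccccc1)c1ccccc1.[Br-] | intermediate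
14 | [8-(2,6-dimethoxyphenyl)-8-oxooctylidene]triphenylphosphorane | COc1cccc(OC)c1C(=O)CCCCCCC=P(c1ccccc1)(c1ccccc1)c1ccccc1 | intermediate (not isolated)
15 | 1-(2,6-dimethoxyphenyl)-9-{3-[2-[9-(2,6-dimethoxyphenyl)-9-oxonon-1-en-1-yl]-4,5-dimethoxyphenyl]-4,5-dimethoxyphenyl}non-8-en-1-one, drawn as the expected major (Z,Z) isomer | COc1cccc(OC)c1C(=O)CCCCCC/C=C\c1cc(OC)c(OC)c(-c2cc(OC)c(OC)cc2/C=C\CCCCCCC(=O)c2c(OC)cccc2OC)c1 | intermediate
16 | 1-(2,6-dimethoxyphenyl)-9-{3-[2-[9-(2,6-dimethoxyphenyl)-9-oxononyl]-4,5-dimethoxyphenyl]-4,5-dimethoxyphenyl}nonan-1-one | COc1cccc(OC)c1C(=O)CCCCCCCCc1cc(OC)c(OC)c(-c2cc(OC)c(OC)cc2CCCCCCCCC(=O)c2c(OC)cccc2OC)c1 | intermediate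
17 | 1-(2,6-dihydroxyphenyl)-9-{3-[2-[9-(2,6-dihydroxyphenyl)-9-oxononyl]-4,5-dihydroxyphenyl]-4,5-dihydroxyphenyl}nonan-1-one | O=C(CCCCCCCCc1cc(O)c(O)c(-c2cc(O)c(O)cc2CCCCCCCCC(=O)c2c(O)cccc2O)c1)c1c(O)cccc1O | target

**Count**

Total steps: 11. Longest linear sequence: 8 steps (steps 1, 2, 3, 4, 5, 9, 10, 11); the chain unit 13 is made in a 3-step side branch (steps 6 to 8).

**Steps most likely to fail**

Step 2. The aryl ester, activated by the para methoxycarbonyl group, may be cleaved by carbonate or traces of water. The palladated ring B may also be reduced to Ar–H before C–H palladation, because the ester must first rotate into its minor conformer that brings the two rings together. The fallback sets out from 1 and 2 and returns at 4, and fixes the pairing of the two ring carbons by a halogen and a boron atom. Bromination of 1 (Br2, AcOH, rt) ortho to the hydroxyl should give methyl 3-bromo-4-hydroxy-5-methoxybenzoate F1. Fischer esterification of 2 (MeOH, cat. H2SO4, reflux) gives methyl 2-bromo-4,5-dimethoxybenzoate F2. Miyaura borylation (bis(pinacolato)diboron, Pd(dppf)Cl2, KOAc, dioxane, 90 °C) gives methyl 4,5-dimethoxy-2-(4,4,5,5-tetramethyl-1,3,2-dioxaborolan-2-yl)benzoate F3. Suzuki–Miyaura coupling of F1 with F3 (Pd(PPh3)4, K2CO3, dioxane/H2O, 90 °C) should give methyl 2-[2-hydroxy-3-methoxy-5-(methoxycarbonyl)phenyl]-4,5-dimethoxybenzoate F4, which is not isolated because the phenol closes onto the neighbouring ester to give lactone 4.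

Step 9. Proton transfer from the ketone α-methylene to the ylide, and self-condensation of the keto ylide, may consume the reagent so that the double olefination stalls at the mono-alkene stage. The fallback sets out from 7 and 8 and returns at 16, and puts the aryl ketones in after the olefination. Heating 8 with PPh3 (MeCN, reflux) gives (7-carboxyheptyl)triphenylphosphonium bromide F5. Two equivalents of NaN(SiMe3)2 per salt (THF, 0 °C) generate sodium 8-(triphenylphosphoranylidene)octanoate F6, which olefinates both aldehydes of 7 to give 9-{3-[2-(8-carboxyoct-1-en-1-yl)-4,5-dimethoxyphenyl]-4,5-dimethoxyphenyl}non-8-enoic acid F7. Hydrogenation (H2, Pd/C, EtOAc) gives 9-{3-[2-(8-carboxyoctyl)-4,5-dimethoxyphenyl]-4,5-dimethoxyphenyl}nonanoic acid F8. Coupling with MeNHOMe·HCl (EDC·HCl, i-Pr2NEt, CH2Cl2) gives 9-{3-[2-[9-(methoxy(methyl)amino)-9-oxononyl]-4,5-dimethoxyphenyl]-4,5-dimethoxyphenyl}-N-methoxy-N-methylnonanamide F9. Addition of excess 11 (made from 10 and n-BuLi as in step 7; THF, −78 → 0 °C) to both amide groups gives 16.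

Step 11. Cleavage of eight ethers may stop short, with boron chelates at the ortho-hydroxy ketones holding back partly methylated material, and the free bis-catechol may oxidise in air during chromatography. The fallback sets out from 16 and returns at 17 by a capture-and-release sequence, so that purification is done on a protected derivative. After BBr3 cleavage the crude polyphenol is not purified but peracetylated (Ac2O, pyridine, DMAP, rt) to 2-{9-[3-[2-[9-(2,6-diacetoxyphenyl)-9-oxononyl]-4,5-diacetoxyphenyl]-4,5-diacetoxyphenyl]nonanoyl}-1,3-phenylene diacetate F10. This octaacetate is stable to air and silica gel and separates from under-cleaved material. Acid methanolysis (HCl in degassed MeOH, rt, under Ar) then releases 17 without passing through oxidisable phenolates.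

**Further compounds**

F1 | step 2 | methyl 3-bromo-4-hydroxy-5-methoxybenzoate | COC(=O)c1cc(Br)c(O)c(OC)c1
F2 | step 2 | methyl 2-bromo-4,5-dimethoxybenzoate | COC(=O)c1cc(OC)c(OC)cc1Br
F3 | step 2 | methyl 4,5-dimethoxy-2-(4,4,5,5-tetramethyl-1,3,2-dioxaborolan-2-yl)benzoate | COC(=O)c1cc(OC)c(OC)cc1B1OC(C)(C)C(C)(C)O1
F4 | step 2 | methyl 2-[2-hydroxy-3-methoxy-5-(methoxycarbonyl)phenyl]-4,5-dimethoxybenzoate (not isolated) | COC(=O)c1cc(OC)c(O)c(-c2cc(OC)c(OC)cc2C(=O)OC)c1
F5 | step 9 | (7-carboxyheptyl)triphenylphosphonium bromide | OC(=O)CCCCCCC[P+](c1ccccc1)(c1ccccc1)c1ccccc1.[Br-]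
F6 | step 9 | sodium 8-(triphenylphosphoranylidene)octanoate (not isolated) | [Na+].[O-]C(=O)CCCCCCC=P(c1ccccc1)(c1ccccc1)c1ccccc1
F7 | step 9 | 9-{3-[2-(8-carboxyoct-1-en-1-yl)-4,5-dimethoxyphenyl]-4,5-dimethoxyphenyl}non-8-enoic acid, drawn as the (Z,Z) isomer | OC(=O)CCCCCC/C=C\c1cc(OC)c(OC)c(-c2cc(OC)c(OC)cc2/C=C\CCCCCCC(=O)O)c1
F8 | step 9 | 9-{3-[2-(8-carboxyoctyl)-4,5-dimethoxyphenyl]-4,5-dimethoxyphenyl}nonanoic acid | OC(=O)CCCCCCCCc1cc(OC)c(OC)c(-c2cc(OC)c(OC)cc2CCCCCCCCC(=O)O)c1
F9 | step 9 | 9-{3-[2-[9-(methoxy(methyl)amino)-9-oxononyl]-4,5-dimethoxyphenyl]-4,5-dimethoxyphenyl}-N-methoxy-N-methylnonanamide | CON(C)C(=O)CCCCCCCCc1cc(OC)c(OC)c(-c2cc(OC)c(OC)cc2CCCCCCCCC(=O)N(C)OC)c1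
F10 | step 11 | 2-{9-[3-[2-[9-(2,6-diacetoxyphenyl)-9-oxononyl]-4,5-diacetoxyphenyl]-4,5-diacetoxyphenyl]nonanoyl}-1,3-phenylene diacetate (octaacetate of 17) | CC(=O)Oc1cccc(OC(C)=O)c1C(=O)CCCCCCCCc1cc(OC(C)=O)c(OC(C)=O)c(-c2cc(OC(C)=O)c(OC(C)=O)cc2CCCCCCCCC(=O)c2c(OC(C)=O)cccc2OC(C)=O)c1
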